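Retrosynthesis (macrolide numbering: C1 = lactone carbonyl, ring oxygen on C13, exo-methylene on C10):
1. Target ⇐ bis-silyl-protected macrolide by desilylation; the labile C2 centre is equilibrated last.
2. The only ring (14-membered) is closed at C10–C11 by a new ring-closing, branch-selective oxidative boron-Heck reaction of an open-chain alkenyl boronate/terminal alkene, which also creates the exo-methylene diene.
3. The open-chain β-keto ester ⇐ C2–C3 samarium Reformatsky union of a C3–C10 aldehyde with the α-bromopropanoate of the C11–C13 boronate alcohol, then oxidation.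
4. C3–C10 aldehyde ⇐ C5–C6 acetylide opening of a Sharpless epoxide (sets C4), then trans-hydrostannation/methyl Stille coupling (6E alkene); C8 comes from an Evans allylation.
5. C11–C13 piece ⇐ (R)-pent-1-yn-3-ol by methylalumination–iodination, Miyaura borylation and acylation.

Assumption: (R)-pent-1-yn-3-ol is bought as the single enantiomer, and C2 (between two carbonyls, configurationally labile) is taken to prefer the (2R) configuration of the target at equilibrium.

Step 1
Reactants: 1 (4R)-4-benzyl-3-propanoyl-1,3-oxazolidin-2-one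
Product: 3 (4R)-4-benzyl-3-[(2S)-2-methylpent-4-enoyl]-1,3-oxazolidin-2-one, via sodium Z-enolate 2 (not isolated)
Conditions: NaN(SiMe3)2, THF, −78 °C; allyl iodide, −78 → −40 °C
Reagents that add atoms: allyl iodide (3-iodoprop-1-ene), C=CCI
Why: Evans asymmetric alkylation; the chelated Z-enolate 2 is allylated on the face opposite the benzyl group, which sets C8 as (S).

Step 2
Reactants: 3 (4R)-4-benzyl-3-[(2S)-2-methylpent-4-enoyl]-1,3-oxazolidin-2-one
Product: 4 (2S)-2-methylpent-4-en-1-ol
Conditions: LiBH4, MeOH (1 equiv), Et2O, 0 °C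
Reagents that add atoms: none
Why: Reductive cleavage of the imide by borohydride frees the primary alcohol without touching the α-stereocentre or the alkene; the auxiliary is recovered.

Step 3
Reactants: 4 (2S)-2-methylpent-4-en-1-ol
Product: 6 (3S)-1,1-dibromo-3-methylhexa-1,5-diene, via (2S)-2-methylpent-4-enal 5 (not isolated)
Conditions: TEMPO (cat.), PhI(OAc)2, CH2Cl2, rt; aqueous wash, dried solution added to CBr4/PPh3 (1:2), CH2Cl2, 0 °C
Reagents that add atoms: carbon tetrabromide, BrC(Br)(Br)Br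
Why: Nitroxyl-catalysed oxidation gives the volatile, epimerisable aldehyde 5 under near-neutral conditions, and it is trapped at once by Corey–Fuchs dibromo-olefination (Wittig type), so C8 is not scrambled; the CBr4 carbon becomes C6.

Step 4
Reactants: 7 2-methylidenepropane-1,3-diol
Product: 8 2-{[(4-methoxyphenyl)methoxy]methyl}prop-2-en-1-ol
Conditions: Ag2O, 4-methoxybenzyl chloride (1 equiv), CH2Cl2, rt (diol in excess)
Reagents that add atoms: 4-methoxybenzyl chloride, COc1ccc(CCl)cc1
Why: Silver-oxide-mediated Williamson etherification of a symmetrical diol stops at the mono-ether, which differentiates the two arms (PMB arm = future C3).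

Step 5
Reactants: 8 2-{[(4-methoxyphenyl)methoxy]methyl}prop-2-en-1-ol
Product: 9 [(2S)-2-{[(4-methoxyphenyl)methoxy]methyl}oxiran-2-yl]methanol
Conditions: Ti(OiPr)4 (10 mol%), L-(+)-diisopropyl tartrate (12 mol%), t-BuOOH, 4 Å MS, CH2Cl2, −20 °C
Reagents that add atoms: tert-butyl hydroperoxide, CC(C)(C)OO
Why: Sharpless asymmetric epoxidation; with the L-(+)-tartrate the oxygen is delivered to the face that gives the (S)-epoxide (same sense as for 2-methylallyl alcohol), fixing the future C4: epoxide O becomes the C4 hydroxyl, epoxide CH2 becomes C5, the free CH2OH becomes the C4 hydroxymethyl group and the PMB arm becomes C3.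

Step 6
Reactants: 6 (3S)-1,1-dibromo-3-methylhexa-1,5-diene; 9 [(2S)-2-{[(4-methoxyphenyl)methoxy]methyl}oxiran-2-yl]methanol
Product: 12 (2R,6S)-2-{[(4-methoxyphenyl)methoxy]methyl}-6-methylnon-8-en-4-yne-1,2-diol, via lithium acetylide 10 (not isolated), via lithium epoxy-alkoxide 11 (not isolated)
Conditions: 6, n-BuLi (2.0 equiv), THF, −78 → 0 °C; 9, n-BuLi (1.0 equiv), THF, −78 °C; combine, BF3·OEt2, −78 °C; aq. NH4Cl
Reagents that add atoms: none
Why: The second stage of the Corey–Fuchs sequence gives acetylide 10, which opens the BF3-activated epoxide of 11 at its unsubstituted carbon (SN2 epoxide alkynylation), forming C5–C6 with C4 untouched; a Payne rearrangement of 11 is degenerate and cannot erode the ee.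

Step 7
Reactants: 12 (2R,6S)-2-{[(4-methoxyphenyl)methoxy]methyl}-6-methylnon-8-en-4-yne-1,2-diol
Product: 13 (2R,4Z,6S)-2-{[(4-methoxyphenyl)methoxy]methyl}-6-methyl-4-(tributylstannyl)nona-4,8-diene-1,2-diol
Conditions: [Cp*RuCl]4 (2.5 mol%), Bu3SnH, CH2Cl2, rt
Reagents that add atoms: tributyltin hydride, CCCC[SnH](CCCC)CCCC
Why: Hydroxyl-directed ruthenium-catalysed trans-hydrostannation; hydrogen bonding of the free C4 hydroxyls to the Ru–Cl unit steers tin to the proximal alkyne carbon C6 and hydrogen trans to it onto C7, which fixes the alkene geometry, while the terminal alkene is left alone.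

Step 8
Reactants: 13 (2R,4Z,6S)-2-{[(4-methoxyphenyl)methoxy]methyl}-6-methyl-4-(tributylstannyl)nona-4,8-diene-1,2-diol
Product: 14 (2R,4E,6S)-2-{[(4-methoxyphenyl)methoxy]methyl}-4,6-dimethylnona-4,8-diene-1,2-diol
Conditions: Pd(PPh3)4 (10 mol%), Cu(O2CC4H3S) (copper thiophene-2-carboxylate), [NBu4][Ph2PO2], MeI, DMF, rt
Reagents that add atoms: iodomethane, CI
Why: Copper-assisted Stille cross-coupling with methyl iodide (tin scavenged as phosphinate) replaces tin by methyl with retention, giving the (6E)-trisubstituted alkene.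

Step 9
Reactants: 14 (2R,4E,6S)-2-{[(4-methoxyphenyl)methoxy]methyl}-4,6-dimethylnona-4,8-diene-1,2-diol
Product: 15 1-methoxy-4-({[(2S,4E,6S)-4,6-dimethyl-2-[(triethylsilyl)oxy]-2-{[(triethylsilyl)oxy]methyl}nona-4,8-dien-1-yl]oxy}methyl)benzene
Conditions: Et3SiOTf, 2,6-lutidine, CH2Cl2, −78 → 0 °C
Reagents that add atoms: triethylsilyl trifluoromethanesulfonate, CC[Si](CC)(CC)OS(=O)(=O)C(F)(F)F
Why: Silyl triflate silylation caps both the primary and the hindered tertiary hydroxyl, which later blocks attack of the C4 hydroxyl on C1 (tetronate formation) and retro-aldol loss of formaldehyde.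

Step 10
Reactants: 15 1-methoxy-4-({[(2S,4E,6S)-4,6-dimethyl-2-[(triethylsilyl)oxy]-2-{[(triethylsilyl)oxy]methyl}nona-4,8-dien-1-yl]oxy}methyl)benzene
Product: 16 (2S,4E,6S)-4,6-dimethyl-2-[(triethylsilyl)oxy]-2-{[(triethylsilyl)oxy]methyl}nona-4,8-dien-1-ol
Conditions: DDQ, CH2Cl2/pH 7 buffer, 0 °C
Reagents that add atoms: none
Why: Oxidative cleavage of the PMB ether (hydride abstraction at the electron-rich benzylic position) frees only the C3 hydroxyl; isolated alkenes and silyl ethers are inert, and no conjugated diene is present yet.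

Step 11
Reactants: 16 (2S,4E,6S)-4,6-dimethyl-2-[(triethylsilyl)oxy]-2-{[(triethylsilyl)oxy]methyl}nona-4,8-dien-1-ol
Product: 17 (2R,4E,6S)-4,6-dimethyl-2-[(triethylsilyl)oxy]-2-{[(triethylsilyl)oxy]methyl}nona-4,8-dienal
Conditions: Dess–Martin periodinane, CH2Cl2, rt
Reagents that add atoms: none
Why: Dess–Martin oxidation of the neopentyl alcohol gives a non-enolisable α-silyloxy aldehyde, so no stereocentre is at risk.

Step 12
Reactants: 18 (3R)-pent-1-yn-3-ol
Product: 20 (1E,3R)-1-iodo-2-methylpent-1-en-3-ol, via alkenylalane 19 (not isolated)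
Conditions: AlMe3 (3 equiv), Cp2ZrCl2 (25 mol%), CH2Cl2, 0 °C → rt; then I2, THF, −30 → 0 °C
Reagents that add atoms: trimethylaluminium, C[Al](C)C; iodine, II
Why: Negishi zirconium-catalysed methylalumination adds methyl and aluminium syn across the alkyne with aluminium on the terminal carbon, and iodinolysis with retention gives the (E)-iodide; the C13 carbinol centre (as its aluminium alkoxide) is untouched.

Step 13
Reactants: 20 (1E,3R)-1-iodo-2-methylpent-1-en-3-ol
Product: 21 (1E,3R)-2-methyl-1-(4,4,5,5-tetramethyl-1,3,2-dioxaborolan-2-yl)pent-1-en-3-ol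
Conditions: B2pin2, PdCl2(PPh3)2 (3 mol%), PPh3, KOPh, toluene, 50 °C
Reagents that add atoms: bis(pinacolato)diboron, CC1(C)OB(OC1(C)C)B1OC(C)(C)C(C)(C)O1
Why: Miyaura borylation of the alkenyl iodide proceeds with retention of the E geometry; the weak phenoxide base suppresses Suzuki homocoupling and tolerates the free hydroxyl.

Step 14
Reactants: 21 (1E,3R)-2-methyl-1-(4,4,5,5-tetramethyl-1,3,2-dioxaborolan-2-yl)pent-1-en-3-ol
Product: 22 (1E,3R)-2-methyl-1-(4,4,5,5-tetramethyl-1,3,2-dioxaborolan-2-yl)pent-1-en-3-yl 2-bromopropanoate (both configurations at CHBr)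
Conditions: 2-bromopropanoyl bromide, pyridine, CH2Cl2, 0 °C
Reagents that add atoms: 2-bromopropanoyl bromide, CC(Br)C(Br)=O
Why: Acylation of the secondary allylic alcohol through the acylpyridinium ion leaves the C–B bond alone; the bromine-bearing carbon need not be controlled because it becomes an enolate carbon.

Step 15
Reactants: 17 (2R,4E,6S)-4,6-dimethyl-2-[(triethylsilyl)oxy]-2-{[(triethylsilyl)oxy]methyl}nona-4,8-dienal; 22 (1E,3R)-2-methyl-1-(4,4,5,5-tetramethyl-1,3,2-dioxaborolan-2-yl)pent-1-en-3-yl 2-bromopropanoate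
Product: 24 (1E,3R)-2-methyl-1-(4,4,5,5-tetramethyl-1,3,2-dioxaborolan-2-yl)pent-1-en-3-yl (4R,6E,8S)-3-hydroxy-2,6,8-trimethyl-4-[(triethylsilyl)oxy]-4-{[(triethylsilyl)oxy]methyl}undeca-6,10-dienoate (C2/C3 diastereomers), via samarium enolate 23 (not isolated)
Conditions: SmI2 (2.2 equiv), THF, −78 °C
Reagents that add atoms: none
Why: Samarium Reformatsky reaction; SmI2 reduces the C–Br bond to the trivalent samarium enolate 23, which adds to the hindered non-enolisable aldehyde under neutral conditions that spare the boronate; C2 and C3 are left uncontrolled because C3 is oxidised next and C2 is set in step 18.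

Step 16
Reactants: 24 (1E,3R)-2-methyl-1-(4,4,5,5-tetramethyl-1,3,2-dioxaborolan-2-yl)pent-1-en-3-yl (4R,6E,8S)-3-hydroxy-2,6,8-trimethyl-4-[(triethylsilyl)oxy]-4-{[(triethylsilyl)oxy]methyl}undeca-6,10-dienoate
Product: 25 (1E,3R)-2-methyl-1-(4,4,5,5-tetramethyl-1,3,2-dioxaborolan-2-yl)pent-1-en-3-yl (4R,6E,8S)-2,6,8-trimethyl-3-oxo-4-[(triethylsilyl)oxy]-4-{[(triethylsilyl)oxy]methyl}undeca-6,10-dienoate (C2 epimers)
Conditions: Dess–Martin periodinane, CH2Cl2, 0 °C → rt
Reagents that add atoms: none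
Why: Dess–Martin oxidation turns the C3 carbinol into the ketone and converges the diastereomers to the β-keto ester (C2 epimers); boronate, silyl ethers and alkenes are inert.

Step 17
Reactants: 25 (1E,3R)-2-methyl-1-(4,4,5,5-tetramethyl-1,3,2-dioxaborolan-2-yl)pent-1-en-3-yl (4R,6E,8S)-2,6,8-trimethyl-3-oxo-4-[(triethylsilyl)oxy]-4-{[(triethylsilyl)oxy]methyl}undeca-6,10-dienoate
Product: 26 (5R,7E,9S,12E,14R)-14-ethyl-3,7,9,13-tetramethyl-11-methylidene-5-[(triethylsilyl)oxy]-5-{[(triethylsilyl)oxy]methyl}-1-oxacyclotetradeca-7,12-diene-2,4-dione (epimers at ring C3 = macrolide C2)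
Conditions: Pd(O2CCF3)2 (15 mol%), 2,9-dimethyl-1,10-phenanthroline (30 mol%), O2 (1 atm), NMP/H2O (50:1), 45 °C, syringe-pump addition to 1 mM
Reagents that add atoms: none
Why: Proposed new method: ring-closing, branch-selective aerobic oxidative boron-Heck reaction. The cationic divalent palladium/2,9-dimethylphenanthroline catalyst takes up the (E)-alkenyl group from boron (C11, retention), inserts the only monosubstituted alkene of the molecule in the Markovnikov sense favoured by this hindered cationic catalyst (C11 to the internal carbon C10, Pd to the terminal CH2), and β-hydride elimination can then use only the C10–H, so the C10–C11 bond, the exocyclic methylene and the 14-membered ring arise together. O2 reoxidises the zerovalent palladium so fast that it has little chance to ionise the allylic β-keto ester, and slow addition at 1 mM suppresses oligomerisation and boronate homocoupling; no stereocentre is formed and the 11E geometry is carried over from 21. Closest known reaction type: the intermolecular Pd/2,9-dimethylphenanthroline aerobic oxidative Heck coupling of alkenylboron compounds with unactivated terminal alkenes to branched 1,3-dienes; a macrocyclising version, and one with a β,β-disubstituted alkenyl boronate, has not been described.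

Step 18
Reactants: 26 (5R,7E,9S,12E,14R)-14-ethyl-3,7,9,13-tetramethyl-11-methylidene-5-[(triethylsilyl)oxy]-5-{[(triethylsilyl)oxy]methyl}-1-oxacyclotetradeca-7,12-diene-2,4-dione
Product: 28 (3R,5R,7E,9S,12E,14R)-14-ethyl-5-hydroxy-5-(hydroxymethyl)-3,7,9,13-tetramethyl-11-methylidene-1-oxacyclotetradeca-7,12-diene-2,4-dione (target CNP0240796.7), via C2-epimeric diol mixture 27 (not isolated)
Conditions: HF·pyridine, pyridine, THF, 0 °C → rt; then AcOH (cat.), CH2Cl2, rt
Reagents that add atoms: none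
Why: Fluoride-mediated desilylation removes both silyl ethers under buffered, non-basic conditions that spare the diene, the β-keto lactone and the tertiary ketol, and acid-catalysed keto–enol exchange then equilibrates C2 of 27 to the (2R) epimer (thermodynamic control, see the assumption).

Compound list
1 | (4R)-4-benzyl-3-propanoyl-1,3-oxazolidin-2-one | CCC(=O)N1[C@H](Cc2ccccc2)COC1=O | starting material
2 | sodium (Z)-enolate of 1 | C/C=C(\[O-])N1[C@H](Cc2ccccc2)COC1=O.[Na+] | intermediate
3 | (4R)-4-benzyl-3-[(2S)-2-methylpent-4-enoyl]-1,3-oxazolidin-2-one | C=CC[C@H](C)C(=O)N1[C@H](Cc2ccccc2)COC1=O | intermediate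
4 | (2S)-2-methylpent-4-en-1-ol | OC[C@@H](C)CC=C | intermediate
5 | (2S)-2-methylpent-4-enal | O=C[C@@H](C)CC=C | intermediate
6 | (3S)-1,1-dibromo-3-methylhexa-1,5-diene | BrC(Br)=C[C@@H](C)CC=C | intermediate
7 | 2-methylidenepropane-1,3-diol | C=C(CO)CO | starting material
8 | 2-{[(4-methoxyphenyl)methoxy]methyl}prop-2-en-1-ol | COc1ccc(COCC(=C)CO)cc1 | intermediate
9 | [(2S)-2-{[(4-methoxyphenyl)methoxy]methyl}oxiran-2-yl]methanol | COc1ccc(COC[C@]2(CO)CO2)cc1 | intermediate
10 | lithium (3S)-3-methylhex-5-en-1-yn-1-ide | [Li]C#C[C@@H](C)CC=C | intermediate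
11 | lithium [(2S)-2-{[(4-methoxyphenyl)methoxy]methyl}oxiran-2-yl]methanolate | COc1ccc(COC[C@]2(CO[Li])CO2)cc1 | intermediate
12 | (2R,6S)-2-{[(4-methoxyphenyl)methoxy]methyl}-6-methylnon-8-en-4-yne-1,2-diol | COc1ccc(COC[C@](O)(CO)CC#C[C@@H](C)CC=C)cc1 | intermediate
13 | (2R,4Z,6S)-2-{[(4-methoxyphenyl)methoxy]methyl}-6-methyl-4-(tributylstannyl)nona-4,8-diene-1,2-diol | COc1ccc(COC[C@](O)(CO)C/C(=C/[C@@H](C)CC=C)[Sn](CCCC)(CCCC)CCCC)cc1 | intermediate
14 | (2R,4E,6S)-2-{[(4-methoxyphenyl)methoxy]methyl}-4,6-dimethylnona-4,8-diene-1,2-diol | COc1ccc(COC[C@](O)(CO)C/C(C)=C/[C@@H](C)CC=C)cc1 | intermediate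
15 | 1-methoxy-4-({[(2S,4E,6S)-4,6-dimethyl-2-[(triethylsilyl)oxy]-2-{[(triethylsilyl)oxy]methyl}nona-4,8-dien-1-yl]oxy}methyl)benzene | COc1ccc(COC[C@](O[Si](CC)(CC)CC)(CO[Si](CC)(CC)CC)C/C(C)=C/[C@@H](C)CC=C)cc1 | intermediate
16 | (2S,4E,6S)-4,6-dimethyl-2-[(triethylsilyl)oxy]-2-{[(triethylsilyl)oxy]methyl}nona-4,8-dien-1-ol | OC[C@](O[Si](CC)(CC)CC)(CO[Si](CC)(CC)CC)C/C(C)=C/[C@@H](C)CC=C | intermediate
17 | (2R,4E,6S)-4,6-dimethyl-2-[(triethylsilyl)oxy]-2-{[(triethylsilyl)oxy]methyl}nona-4,8-dienal | O=C[C@](O[Si](CC)(CC)CC)(CO[Si](CC)(CC)CC)C/C(C)=C/[C@@H](C)CC=C | intermediate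
18 | (3R)-pent-1-yn-3-ol | CC[C@@H](O)C#C | starting material
19 | dimethylaluminium alkoxide of (1E,3R)-1-(dimethylalumanyl)-2-methylpent-1-en-3-ol | CC[C@@H](O[Al](C)C)/C(C)=C/[Al](C)C | intermediate
20 | (1E,3R)-1-iodo-2-methylpent-1-en-3-ol | CC[C@@H](O)/C(C)=C/I | intermediate
21 | (1E,3R)-2-methyl-1-(4,4,5,5-tetramethyl-1,3,2-dioxaborolan-2-yl)pent-1-en-3-ol | CC[C@@H](O)/C(C)=C/B1OC(C)(C)C(C)(C)O1 | intermediate
22 | (1E,3R)-2-methyl-1-(4,4,5,5-tetramethyl-1,3,2-dioxaborolan-2-yl)pent-1-en-3-yl 2-bromopropanoate (both configurations at CHBr) | CC[C@@H](OC(=O)C(C)Br)/C(C)=C/B1OC(C)(C)C(C)(C)O1 | intermediate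
23 | diiodosamarium enolate of 22 | CC[C@@H](OC(O[Sm](I)I)=CC)/C(C)=C/B1OC(C)(C)C(C)(C)O1 | intermediate
24 | (1E,3R)-2-methyl-1-(4,4,5,5-tetramethyl-1,3,2-dioxaborolan-2-yl)pent-1-en-3-yl (4R,6E,8S)-3-hydroxy-2,6,8-trimethyl-4-[(triethylsilyl)oxy]-4-{[(triethylsilyl)oxy]methyl}undeca-6,10-dienoate (C2/C3 diastereomers) | CC[C@@H](OC(=O)C(C)C(O)[C@](O[Si](CC)(CC)CC)(CO[Si](CC)(CC)CC)C/C(C)=C/[C@@H](C)CC=C)/C(C)=C/B1OC(C)(C)C(C)(C)O1 | intermediate
25 | (1E,3R)-2-methyl-1-(4,4,5,5-tetramethyl-1,3,2-dioxaborolan-2-yl)pent-1-en-3-yl (4R,6E,8S)-2,6,8-trimethyl-3-oxo-4-[(triethylsilyl)oxy]-4-{[(triethylsilyl)oxy]methyl}undeca-6,10-dienoate (C2 epimers) | CC[C@@H](OC(=O)C(C)C(=O)[C@](O[Si](CC)(CC)CC)(CO[Si](CC)(CC)CC)C/C(C)=C/[C@@H](C)CC=C)/C(C)=C/B1OC(C)(C)C(C)(C)O1 | intermediate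
26 | (5R,7E,9S,12E,14R)-14-ethyl-3,7,9,13-tetramethyl-11-methylidene-5-[(triethylsilyl)oxy]-5-{[(triethylsilyl)oxy]methyl}-1-oxacyclotetradeca-7,12-diene-2,4-dione (epimers at ring C3) | C=C1/C=C(\C)[C@@H](CC)OC(=O)C(C)C(=O)[C@](O[Si](CC)(CC)CC)(CO[Si](CC)(CC)CC)C/C(C)=C/[C@@H](C)C1 | intermediate
27 | (3RS,5R,7E,9S,12E,14R)-14-ethyl-5-hydroxy-5-(hydroxymethyl)-3,7,9,13-tetramethyl-11-methylidene-1-oxacyclotetradeca-7,12-diene-2,4-dione | C=C1/C=C(\C)[C@@H](CC)OC(=O)C(C)C(=O)[C@](O)(CO)C/C(C)=C/[C@@H](C)C1 | intermediate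
28 | (3R,5R,7E,9S,12E,14R)-14-ethyl-5-hydroxy-5-(hydroxymethyl)-3,7,9,13-tetramethyl-11-methylidene-1-oxacyclotetradeca-7,12-diene-2,4-dione (CNP0240796.7) | C=C1/C=C(\C)[C@@H](CC)OC(=O)[C@H](C)C(=O)[C@](O)(CO)C/C(C)=C/[C@@H](C)C1 | target

Total step count: 18. Longest linear sequence: 13 steps (1–3, 6–11, 15–18).

Steps most likely to fail

Step 17 (the new ring closure). The risks are linear instead of branched insertion, boronate homocoupling or protodeboronation, and oligomerisation. The fallback sets out from aldehyde 17 and bromoester 22 and comes back at 26. The C10–C11 bond is made first between the two fragments by the known intermolecular branch-selective oxidative boron-Heck coupling (Pd(O2CCF3)2, 2,9-dimethyl-1,10-phenanthroline, O2, NMP, 45 °C), which gives the open-chain diene aldehyde (3R,4E,8S,9E,12R)-4,8,10-trimethyl-6-methylidene-13-oxo-12-[(triethylsilyl)oxy]-12-{[(triethylsilyl)oxy]methyl}trideca-4,9-dien-3-yl 2-bromopropanoate F1. The ring is then closed at C2–C3 by a known samarium Reformatsky macrocyclisation (SmI2, THF, high dilution, −78 → 0 °C) through the diiodosamarium enolate F2 to the macrocyclic β-hydroxy lactone F3. Dess–Martin oxidation of F3 gives 26.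

Step 7 (regiochemistry of the directed trans-hydrostannation; the hydroxyl is homopropargylic, not propargylic, and the hindered stannane must then be methylated in step 8). The fallback sets out from dibromide 6 and epoxy-alkoxide 11 and comes back at 14, building the trisubstituted alkene before the fragment union. Treatment of 6 with n-BuLi (2 equiv, via 10) and MeI gives the methyl alkyne (4S)-4-methylhept-1-en-5-yne F4. Palladium-catalysed syn-hydrostannation (Bu3SnH, PdCl2(PPh3)2, THF) puts tin on the less hindered, methyl-bearing carbon and gives tributyl[(2E,4S)-4-methylhepta-2,6-dien-2-yl]stannane F5 (minor regioisomer removed by chromatography). Tin–lithium exchange with n-BuLi gives the alkenyllithium [(2Z,4S)-4-methylhepta-2,6-dien-2-yl]lithium F6, which opens 11 at its CH2 terminus with BF3·OEt2 to give diol 14 directly, with the 6E geometry already fixed.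

Step 18 (C2 configuration and survival of the free ketol/β-keto lactone). The equilibrium may not favour (2R) strongly enough. The fallback sets out from 26 and comes back at 28, setting C2 under kinetic control while both hydroxyls are still silylated, so no retro-aldol or tetronate pathway is open. KN(SiMe3)2 in THF at −78 °C gives the potassium enolate of 26 F7. It is protonated from the less hindered face by 2,6-di-tert-butyl-4-methylphenol (or, if substrate control is poor, by the appropriate antipode of a chiral proton donor) to give the (2R)-configured bis-silyl ether F8. Short desilylation with buffered HF·pyridine at 0 °C, without the acid equilibration, then gives 28.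

Further compounds
F1 | step 17 | (3R,4E,8S,9E,12R)-4,8,10-trimethyl-6-methylidene-13-oxo-12-[(triethylsilyl)oxy]-12-{[(triethylsilyl)oxy]methyl}trideca-4,9-dien-3-yl 2-bromopropanoate | O=C[C@](O[Si](CC)(CC)CC)(CO[Si](CC)(CC)CC)C/C(C)=C/[C@@H](C)CC(=C)/C=C(\C)[C@@H](CC)OC(=O)C(C)Br
F2 | step 17 | diiodosamarium enolate of F1 | O=C[C@](O[Si](CC)(CC)CC)(CO[Si](CC)(CC)CC)C/C(C)=C/[C@@H](C)CC(=C)/C=C(\C)[C@@H](CC)OC(O[Sm](I)I)=CC
F3 | step 17 | (5R,7E,9S,12E,14R)-14-ethyl-4-hydroxy-3,7,9,13-tetramethyl-11-methylidene-5-[(triethylsilyl)oxy]-5-{[(triethylsilyl)oxy]methyl}-1-oxacyclotetradeca-7,12-dien-2-one (diastereomers at ring C3/C4) | C=C1/C=C(\C)[C@@H](CC)OC(=O)C(C)C(O)[C@](O[Si](CC)(CC)CC)(CO[Si](CC)(CC)CC)C/C(C)=C/[C@@H](C)C1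
F4 | step 7 | (4S)-4-methylhept-1-en-5-yne | CC#C[C@@H](C)CC=C
F5 | step 7 | tributyl[(2E,4S)-4-methylhepta-2,6-dien-2-yl]stannane | CCCC[Sn](CCCC)(CCCC)/C(C)=C/[C@@H](C)CC=C
F6 | step 7 | [(2Z,4S)-4-methylhepta-2,6-dien-2-yl]lithium | [Li]/C(C)=C/[C@@H](C)CC=C
F7 | step 18 | potassium enolate of 26 | C=C1/C=C(\C)[C@@H](CC)OC(=O)C(C)=C([O-])[C@](O[Si](CC)(CC)CC)(CO[Si](CC)(CC)CC)C/C(C)=C/[C@@H](C)C1.[K+]
F8 | step 18 | (3R,5R,7E,9S,12E,14R)-14-ethyl-3,7,9,13-tetramethyl-11-methylidene-5-[(triethylsilyl)oxy]-5-{[(triethylsilyl)oxy]methyl}-1-oxacyclotetradeca-7,12-diene-2,4-dione | C=C1/C=C(\C)[C@@H](CC)OC(=O)[C@H](C)C(=O)[C@](O[Si](CC)(CC)CC)(CO[Si](CC)(CC)CC)C/C(C)=C/[C@@H](C)C1
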